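The numbers were chosen freely; the result is computed.

Whether coupling partner is left over at 2.5 s is what I reckon here, by counting turnovers.

    catalyst intermediate C → by-product + catalyst intermediate D (k1 = 260 s⁻¹, Ea1 = 60.0 kJ mol⁻¹)
    catalyst intermediate A → catalyst intermediate B (k2 = 300 s⁻¹, Ea2 = 64.0 kJ mol⁻¹)
    catalyst intermediate D ⇌ free catalyst + product (K3 = 0.0094 M, k3 = 230 s⁻¹, Ea3 = 74.0 kJ mol⁻¹, ΔH3 = −70.0 kJ mol⁻¹)
    2 catalyst intermediate B → spent catalyst (k4 = 67000 M⁻¹ s⁻¹, Ea4 = 33.0 kJ mol⁻¹)
    coupling partner + catalyst intermediate B ⇌ catalyst intermediate C (K5 = 400 M⁻¹, k5 = 5100 M⁻¹ s⁻¹, Ea5 = 20.0 kJ mol⁻¹, ΔH5 = −11.0 kJ mol⁻¹)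
    free catalyst + added ligand ⇌ idle complex (K6 = 5400 M⁻¹, k6 = 1300 M⁻¹ s⁻¹, Ea6 = 42.0 kJ mol⁻¹, ΔH6 = −29.0 kJ mol⁻¹)
    starting material + free catalyst ⇌ catalyst intermediate A (K7 = 100 M⁻¹, k7 = 3900 M⁻¹ s⁻¹, Ea7 = 39.0 kJ mol⁻¹, ΔH7 = 0 kJ mol⁻¹)
    (constants at 80 °C)

all flasks: starting material 10 mM; coupling partner 0.600 equiv; free catalyst 2.5 mol%; added ligand 0.38 mM; time 2.5 s

| charge | temperature |
|---|---|
| red | 65 °C |
| green | 80 °C |
| blue | 95 °C |

- the flask with the highest amount of product, in percent of the starting material charged ("all alike" if they lie within 1.5 percentage points) (red / green / blue / all alike)
- final product, as a percentage of the starting material charged, in red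
- final product, as a percentage of the starting material charged, in green
- final product, as a percentage of the starting material charged, in blue

- percentages count the starting material that a species holds: one spent catalyst counts as two
- a step written with two of one species runs at k times the square of its concentration and takes two of it each time
- constants are those at 80 °C; use the activation energies and enthalpies for any other temperature

I reckon green by hand, since its constants stand as given, and I hold starting material and coupling partner at their charges. The coupling partner is the limiting reagent, so the ceiling for product is 0.600 equiv of the starting material charged.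

**First instants.** All the catalyst is free. It meets starting material at 39.0 s⁻¹ and added ligand at 0.494 s⁻¹, so it enters the round far faster than it goes idle, and I leave the idle complex out. Each form then holds catalyst for a stay set by its steps:

free catalyst 0.0290 s; A 0.00333 s; B 0.0343 s; C 0.00385 s; D 0.00435 s

round = 0.0748 s

Intermediate B has the longest stay, with free catalyst close behind at 0.0290 s, so I call B the resting state, and I reckon that it holds 45.8% of the live catalyst.

**The middle.** Each B is captured by coupling partner at 30.6 s⁻¹. While the whole charge is live, it is lost to a second B at 15.4 s⁻¹, so capture is faster. But loss goes with the square of B. If y is the live fraction of the catalyst charge, then y falls at λy², with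

λ = 7.04 s⁻¹

Product, counted in catalyst charges, grows at y divided by the round. Dividing the two rates gives the allowance, the turnovers won per catalyst charge lost while the whole charge is live:

N = 1/(round × λ) = 1.90

As y falls, each catalyst lost buys N/y turnovers, so the count grows with a logarithm:

turnovers = N ln(1 + λt) = 5.55

**The end.** At 2.5 s my reckoning puts the live fraction at 5.38%. So green should stand near 13.9% of the starting material at that time, below the ceiling, with coupling partner left over.

For red and blue I carry a direction, not a number. Loss has the higher activation energy, so heat favours loss over capture. I put red first and blue last, with a gap I can't size by hand.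

The forecast gives 15% for red, 14.5% for green and 13.5% for blue, with red highest, since “Heating favours deactivation”.

At 2.5 s the flasks stand at 12.6% in red, 12.3% in green and 11.8% in blue, a spread inside the margin, so the answer is all alike. My green figure stands 1.6 percentage points high. At that time green has 79% of its coupling partner left and spent catalyst at 88.8% of the catalyst charge. The allowance, run out to 25.0 s, gives 24.6%, and green reads 23.8% there.

The neighbour is blue with 0.360 equiv of coupling partner. I reckon it with the constants as given at 80 °C, unscaled for blue's temperature: the stay on B stretches to 0.0571 s, the round to 0.0976 s, and λ to 11.5 s⁻¹. The allowance therefore falls to 0.893. I take the ratio of these turnovers to those reckoned before and apply it to blue's result, which gives 6.43%. The neighbour gives 6.60%, with 82% of its coupling partner left.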